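**Retrosynthetic overview** (target numbering: main chain C1 = lactone carbonyl to C20 = terminal =CH2; butenolide ring O–C1–C2=C3–C4)

1. Feature the strategy rests on: the C18 secondary carbinol carrying the C19 isopropenyl group (C19=C20, C19–CH3) is the 1,3-transposed form of a terminal (E)-allylic primary alcohol at C20, which is what SeO2 installs on the prenyl end of farnesol (farnesol = C9–C20).
2. Key disconnection: the C18–O and C19–O bonds of a transient C18/C19 oxirane, made by tartrate-controlled epoxidation of 12-hydroxyfarnesyl acetate; a C20 iodide and zinc then open it to the C18 carbinol and the C19=C20 alkene.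
3. C8–C9 by propargylation of the farnesyl-type bromide with lithiated TMS-propyne (C6–C8); C5 from formaldehyde; C6=C7 geometry from Red-Al/I2; the C7 hydroxymethyl by Stille coupling.
4. C4–C5 by allylation of dilithiated 3-furanmethanol (C1–C4 plus the C3 hydroxymethyl); furan to 5-hydroxybutenolide with singlet oxygen; C4 set by CBS reduction of the ring-opened keto ester, then lactonisation.
5. Ring order: oxirane (formed step 3, opened step 5), furan (purchased), furan endoperoxide and lactol (step 17), butenolide (step 19).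

Key step: step 3

Remark: atoms are given in target numbering; the acetal carbon of 25 and 26 forms as both epimers, which is immaterial because step 19 sets C4, and organolithium steps are taken as quenched with water.

**Route**

Step 1
Reactants: 1 (2E,6E)-farnesol
Product: 2 (2E,6E)-farnesyl acetate
Conditions: Ac2O, pyridine, DMAP (cat.), CH2Cl2, 0 °C to rt
Reagents that add atoms: acetic anhydride CC(=O)OC(C)=O
Why: DMAP-catalysed acylation caps the C9 primary allylic alcohol so that it can neither direct the later oxidations nor bind titanium.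

Step 2
Reactants: 2 (2E,6E)-farnesyl acetate
Product: 3 (2E,6E,10E)-12-hydroxyfarnesyl acetate
Conditions: SeO2 (0.3 equiv), t-BuOOH (3 equiv), salicylic acid (0.1 equiv), CH2Cl2, 0 °C to rt
Reagents that add atoms: selenium dioxide O=[Se]=O (oxygen donor, turned over); tert-butyl hydroperoxide CC(C)(C)OO (terminal oxidant)
Why: Catalytic SeO2 allylic hydroxylation (ene reaction then [2,3]-sigmatropic shift) should oxidise the E-methyl of the terminal, most electron-rich trisubstituted alkene, the alkene next to the acetate being deactivated; any over-oxidised enal can be returned with NaBH4.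

Step 3
Reactants: 3 (2E,6E,10E)-12-hydroxyfarnesyl acetate
Product: 4 (2E,6E)-9-[(2R,3R)-3-(hydroxymethyl)-3-methyloxiran-2-yl]-3,7-dimethylnona-2,6-dien-1-yl acetate
Conditions: Ti(Oi-Pr)4 (0.2 equiv), D-(−)-diethyl tartrate (0.25 equiv), t-BuOOH (2 equiv, decane), 4 Å MS, CH2Cl2, −20 °C
Reagents that add atoms: tert-butyl hydroperoxide CC(C)(C)OO
Why: Katsuki–Sharpless asymmetric epoxidation: the C20 alkoxide of 3 and the hydroperoxide exchange onto the titanium tartrate complex, and the distal peroxide oxygen is transferred to the C18=C19 π bond of the bound allylic alkoxide, the closest known case being epoxidation of (E)-2-methyl-2-alken-1-ols. The oxirane closes by concerted [2+1] oxygen-atom transfer, both C–O bonds forming on one alkene face, so the E geometry becomes the trans relation of C17 and the hydroxymethyl group. C18 (R) and C19 (R) are both set by the ligand, since D-(−)-tartrate delivers oxygen to the face that gives the (2R,3R)-epoxy alcohol of an E-2-methyl-2-alkenol. The step needs site selectivity among four alkenes and enantiofacial selectivity; the first is secured because only the alkene bearing the free hydroxymethyl can bind titanium (the other primary alcohol is an acetate), the second by the tartrate. Molecular sieves keep the catalyst turning over and suppress opening of the epoxide.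

Step 4
Reactants: 4 (2E,6E)-9-[(2R,3R)-3-(hydroxymethyl)-3-methyloxiran-2-yl]-3,7-dimethylnona-2,6-dien-1-yl acetate
Product: 5 (2E,6E)-9-[(2R,3S)-3-(iodomethyl)-3-methyloxiran-2-yl]-3,7-dimethylnona-2,6-dien-1-yl acetate
Conditions: I2, PPh3, imidazole, CH2Cl2, 0 °C
Reagents that add atoms: iodine II
Why: Appel-type iodination displaces the alkoxyphosphonium by iodide in an SN2 step at C20 under buffered neutral conditions, leaving oxirane, acetate and both stereocentres untouched (the C19 descriptor changes only through CIP priority).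

Step 5
Reactants: 5 (2E,6E)-9-[(2R,3S)-3-(iodomethyl)-3-methyloxiran-2-yl]-3,7-dimethylnona-2,6-dien-1-yl acetate
Product: 6 (2E,6E,10R)-10-hydroxy-3,7,11-trimethyldodeca-2,6,11-trien-1-yl acetate
Conditions: Zn dust (activated), AcOH (1.5 equiv), EtOH, 60 °C
Reagents that add atoms: none
Why: Reductive β-elimination (zinc insertion into C–I, then strain-releasing opening of the oxirane) forms C19=C20 and frees the C18 alkoxide; the C18–O bond is never broken, so 18R is retained.

Step 6
Reactants: 6 (2E,6E,10R)-10-hydroxy-3,7,11-trimethyldodeca-2,6,11-trien-1-yl acetate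
Product: 7 (2E,6E,10R)-10-(tert-butyldimethylsilyloxy)-3,7,11-trimethyldodeca-2,6,11-trien-1-yl acetate
Conditions: TBSCl, imidazole, DMF, rt
Reagents that add atoms: tert-butyldimethylsilyl chloride CC(C)(C)[Si](C)(C)Cl
Why: Imidazole-promoted silylation protects the C18 allylic carbinol for the organometallic steps without touching the stereocentre.

Step 7
Reactants: 7 (2E,6E,10R)-10-(tert-butyldimethylsilyloxy)-3,7,11-trimethyldodeca-2,6,11-trien-1-yl acetate
Product: 8 (2E,6E,10R)-10-(tert-butyldimethylsilyloxy)-3,7,11-trimethyldodeca-2,6,11-trien-1-ol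
Conditions: K2CO3 (cat.), MeOH, rt
Reagents that add atoms: none
Why: Base-catalysed transesterification (methanolysis) removes the acetate while the secondary TBS ether is stable.

Step 8
Reactants: 8 (2E,6E,10R)-10-(tert-butyldimethylsilyloxy)-3,7,11-trimethyldodeca-2,6,11-trien-1-ol
Product: 10 (2E,6E,10R)-1-bromo-10-(tert-butyldimethylsilyloxy)-3,7,11-trimethyldodeca-2,6,11-triene, via allylic mesylate 9 (not isolated)
Conditions: MsCl, Et3N, THF, −40 °C; then LiBr, THF, −40 to 0 °C
Reagents that add atoms: lithium bromide [Li+].[Br-]; methanesulfonyl chloride CS(Cl)(=O)=O (atoms kept only in 9)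
Why: Sulfonylation then SN2 displacement by bromide at the primary allylic carbon under non-acidic conditions keeps the alkene geometry and the silyl ether and avoids allylic transposition.

Step 9
Reactants: 10 (2E,6E,10R)-1-bromo-10-(tert-butyldimethylsilyloxy)-3,7,11-trimethyldodeca-2,6,11-triene; 11 1-(trimethylsilyl)propyne
Product: 13 (5E,9E,13R)-13-(tert-butyldimethylsilyloxy)-6,10,14-trimethyl-1-(trimethylsilyl)pentadeca-5,9,14-trien-1-yne, via 3-lithio-1-(trimethylsilyl)propyne 12 (not isolated)
Conditions: 11 (1.5 equiv), n-BuLi, THF, −78 to −20 °C; then 10, −78 °C to rt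
Reagents that add atoms: n-butyllithium [Li]CCCC (lithium kept only in 12)
Why: Alkylation of a propargyl anion: the silyl-capped propargyllithium attacks the allylic bromide by SN2 through its CH2 terminus (the silyl group disfavours the allenyl mode), forming C8–C9.

Step 10
Reactants: 13 (5E,9E,13R)-13-(tert-butyldimethylsilyloxy)-6,10,14-trimethyl-1-(trimethylsilyl)pentadeca-5,9,14-trien-1-yne
Product: 14 (5E,9E,13R)-13-(tert-butyldimethylsilyloxy)-6,10,14-trimethylpentadeca-5,9,14-trien-1-yne
Conditions: K2CO3, MeOH, rt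
Reagents that add atoms: none
Why: Methoxide-mediated protodesilylation cleaves only the alkynyl C–Si bond, the O–TBS ether being inert under these conditions.

Step 11
Reactants: 14 (5E,9E,13R)-13-(tert-butyldimethylsilyloxy)-6,10,14-trimethylpentadeca-5,9,14-trien-1-yne
Product: 16 (6E,10E,14R)-14-(tert-butyldimethylsilyloxy)-7,11,15-trimethylhexadeca-6,10,15-trien-2-yn-1-ol, via lithium acetylide 15 (not isolated)
Conditions: n-BuLi, THF, −78 °C; (CH2O)n, −78 °C to rt
Reagents that add atoms: formaldehyde (as paraformaldehyde) C=O; n-butyllithium [Li]CCCC (lithium kept only in 15)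
Why: Acetylide addition to formaldehyde (alkynylation of an aldehyde) adds C5 as the propargylic carbinol needed to direct the next step.

Step 12
Reactants: 16 (6E,10E,14R)-14-(tert-butyldimethylsilyloxy)-7,11,15-trimethylhexadeca-6,10,15-trien-2-yn-1-ol
Product: 18 (2Z,6E,10E,14R)-14-(tert-butyldimethylsilyloxy)-3-iodo-7,11,15-trimethylhexadeca-2,6,10,15-tetraen-1-ol, via cyclic vinylalanate 17 (not isolated)
Conditions: Red-Al, THF, 0 °C to rt; EtOAc; then I2, THF, −78 °C
Reagents that add atoms: iodine II; sodium bis(2-methoxyethoxy)aluminium hydride [Na+].COCCO[AlH2-]OCCOC (aluminium and sodium kept only in 17)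
Why: Alkoxide-directed trans-hydroalumination puts hydride on C6 and aluminium on C7 within a five-membered alkoxyvinylalanate, and iodinolysis with retention gives the (Z)-3-iodoallylic alcohol, which fixes the C6=C7 geometry of the target.

Step 13
Reactants: 18 (2Z,6E,10E,14R)-14-(tert-butyldimethylsilyloxy)-3-iodo-7,11,15-trimethylhexadeca-2,6,10,15-tetraen-1-ol
Product: 19 (2Z,6E,10E,14R)-1-bromo-14-(tert-butyldimethylsilyloxy)-3-iodo-7,11,15-trimethylhexadeca-2,6,10,15-tetraene
Conditions: CBr4, PPh3, 2,6-lutidine, CH2Cl2, −20 to 0 °C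
Reagents that add atoms: carbon tetrabromide BrC(Br)(Br)Br
Why: Appel bromination (SN2 at the primary allylic C5 through the alkoxyphosphonium) is neutral and leaves the vinyl iodide, the silyl ether and all alkene geometries intact.

Step 14
Reactants: 19 (2Z,6E,10E,14R)-1-bromo-14-(tert-butyldimethylsilyloxy)-3-iodo-7,11,15-trimethylhexadeca-2,6,10,15-tetraene; 20 3-furanmethanol
Product: 22 {2-[(2Z,6E,10E,14R)-14-(tert-butyldimethylsilyloxy)-3-iodo-7,11,15-trimethylhexadeca-2,6,10,15-tetraen-1-yl]furan-3-yl}methanol, via dilithiated 3-furanmethanol 21 (not isolated)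
Conditions: 20 (1.5 equiv), n-BuLi (2.0 equiv per 20), TMEDA, THF, −78 to 0 °C; then 19, −78 to 0 °C
Reagents that add atoms: n-butyllithium [Li]CCCC (lithium kept only in 21)
Why: Alkoxide-directed ortho-lithiation at the furan α-position next to the CH2OLi group, then SN2 C-allylation by the primary allylic bromide (the carbanion is far more nucleophilic than the alkoxide), forms C4–C5; a furyllithium is too weakly basic for iodine–lithium exchange with the vinyl iodide.

Step 15
Reactants: 22 {2-[(2Z,6E,10E,14R)-14-(tert-butyldimethylsilyloxy)-3-iodo-7,11,15-trimethylhexadeca-2,6,10,15-tetraen-1-yl]furan-3-yl}methanol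
Product: 23 {2-[(2Z,6E,10E,14R)-14-(tert-butyldimethylsilyloxy)-3-(hydroxymethyl)-7,11,15-trimethylhexadeca-2,6,10,15-tetraen-1-yl]furan-3-yl}methanol
Conditions: Bu3SnCH2OH (2 equiv), Pd(PPh3)4 (10 mol%), dioxane, 90 °C
Reagents that add atoms: (tributylstannyl)methanol CCCC[Sn](CCCC)(CCCC)CO
Why: Migita–Kosugi–Stille coupling: oxidative addition into the vinyl C–I bond and reductive elimination both proceed with retention, and the α-oxygenated methyl group transfers from tin in preference to butyl, so the C7 hydroxymethyl ends up cis to C5.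

Step 16
Reactants: 23 {2-[(2Z,6E,10E,14R)-14-(tert-butyldimethylsilyloxy)-3-(hydroxymethyl)-7,11,15-trimethylhexadeca-2,6,10,15-tetraen-1-yl]furan-3-yl}methanol
Product: 24 2-[(2Z,6E,10E,14R)-14-(tert-butyldimethylsilyloxy)-3-(tert-butyldimethylsilyloxymethyl)-7,11,15-trimethylhexadeca-2,6,10,15-tetraen-1-yl]-3-(tert-butyldimethylsilyloxymethyl)furan
Conditions: TBSCl (2.5 equiv), imidazole, DMF, rt
Reagents that add atoms: tert-butyldimethylsilyl chloride CC(C)(C)[Si](C)(C)Cl
Why: Imidazole-promoted silylation caps both primary alcohols so that the oxidation, esterification and borane steps see no free hydroxyl.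

Step 17
Reactants: 24 2-[(2Z,6E,10E,14R)-14-(tert-butyldimethylsilyloxy)-3-(tert-butyldimethylsilyloxymethyl)-7,11,15-trimethylhexadeca-2,6,10,15-tetraen-1-yl]-3-(tert-butyldimethylsilyloxymethyl)furan
Product: 26 5-hydroxy-4-(tert-butyldimethylsilyloxymethyl)-5-[(2Z,6E,10E,14R)-14-(tert-butyldimethylsilyloxy)-3-(tert-butyldimethylsilyloxymethyl)-7,11,15-trimethylhexadeca-2,6,10,15-tetraen-1-yl]furan-2(5H)-one (both C4 epimers), via furan endoperoxide 25 (not isolated)
Conditions: O2, hν (visible), tetraphenylporphyrin (cat.), i-Pr2NEt, CH2Cl2, −78 °C, stopped when the furan is consumed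
Reagents that add atoms: oxygen O=O
Why: [4+2] cycloaddition of singlet oxygen across the furan diene gives endoperoxide 25, from which the amine removes the only hydrogen on a peroxide-bearing carbon (C1–H) in a Kornblum–DeLaMare-type fragmentation, so the carbonyl must appear at C1 and the hemiketal at C4; the electron-rich 2,3-dialkylfuran should react far faster than the trisubstituted alkenes undergo the ene reaction at −78 °C.

Step 18
Reactants: 26 5-hydroxy-4-(tert-butyldimethylsilyloxymethyl)-5-[(2Z,6E,10E,14R)-14-(tert-butyldimethylsilyloxy)-3-(tert-butyldimethylsilyloxymethyl)-7,11,15-trimethylhexadeca-2,6,10,15-tetraen-1-yl]furan-2(5H)-one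
Product: 27 methyl (2Z,6Z,10E,14E,18R)-18-(tert-butyldimethylsilyloxy)-3,7-bis(tert-butyldimethylsilyloxymethyl)-11,15,19-trimethyl-4-oxoicosa-2,6,10,14,19-pentaenoate
Conditions: MeI, KHCO3, DMF, 0 °C to rt, dark
Reagents that add atoms: iodomethane CI
Why: The lactol is the ring tautomer of the (Z)-4-oxo-2-enoic acid, so bicarbonate generates the ring-opened carboxylate and SN2 O-alkylation traps it as the open methyl ester with the C4 ketone revealed; the weak base, low temperature and darkness are chosen to avoid migration of the C6 alkene into conjugation and Z to E isomerisation.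

Step 19
Reactants: 27 methyl (2Z,6Z,10E,14E,18R)-18-(tert-butyldimethylsilyloxy)-3,7-bis(tert-butyldimethylsilyloxymethyl)-11,15,19-trimethyl-4-oxoicosa-2,6,10,14,19-pentaenoate
Product: 29 (5R)-4-(tert-butyldimethylsilyloxymethyl)-5-[(2Z,6E,10E,14R)-14-(tert-butyldimethylsilyloxy)-3-(tert-butyldimethylsilyloxymethyl)-7,11,15-trimethylhexadeca-2,6,10,15-tetraen-1-yl]furan-2(5H)-one, via (4R)-hydroxy ester 28 (not isolated)
Conditions: (S)-Me-CBS (0.5 equiv), catecholborane (2 equiv), toluene, −78 °C; aq. NaHCO3 work-up; PPTS (cat.), CH2Cl2, rt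
Reagents that add atoms: none
Why: Corey–Bakshi–Shibata reduction: the ketone binds the oxazaborolidine boron anti to its larger α-branched alkenyl flank (C3) and the nitrogen-bound catecholborane delivers hydride to the face that, by analogy with acetophenone giving the R carbinol under the S catalyst (O > C3 alkenyl > C5H2), should set 4R; catecholborane at −78 °C does not hydroborate the isolated alkenes, and the Z-γ-hydroxy ester closes the butenolide by 5-exo-trig transesterification with loss of methanol.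

Step 20
Reactants: 29 (5R)-4-(tert-butyldimethylsilyloxymethyl)-5-[(2Z,6E,10E,14R)-14-(tert-butyldimethylsilyloxy)-3-(tert-butyldimethylsilyloxymethyl)-7,11,15-trimethylhexadeca-2,6,10,15-tetraen-1-yl]furan-2(5H)-one
Product: 30 Hippolide H
Conditions: HF·pyridine, pyridine, THF, 0 °C to rt
Reagents that add atoms: none
Why: Fluoride-driven desilylation removes all three TBS groups, and the acidic fluoride source avoids base-mediated epimerisation at the γ-position (C4–H) of the butenolide and transposition of the C18 allylic alcohol.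

**Compound list**

1 | (2E,6E)-farnesol | CC(C)=CCC/C(C)=C/CC/C(C)=C/CO | starting material
2 | (2E,6E)-farnesyl acetate | CC(C)=CCC/C(C)=C/CC/C(C)=C/COC(C)=O | intermediate
3 | (2E,6E,10E)-12-hydroxyfarnesyl acetate [(2E,6E,10E)-12-hydroxy-3,7,11-trimethyldodeca-2,6,10-trien-1-yl acetate] | OC/C(C)=C/CC/C(C)=C/CC/C(C)=C/COC(C)=O | intermediate
4 | (2E,6E)-9-[(2R,3R)-3-(hydroxymethyl)-3-methyloxiran-2-yl]-3,7-dimethylnona-2,6-dien-1-yl acetate | OC[C@@]1(C)O[C@@H]1CC/C(C)=C/CC/C(C)=C/COC(C)=O | intermediate
5 | (2E,6E)-9-[(2R,3S)-3-(iodomethyl)-3-methyloxiran-2-yl]-3,7-dimethylnona-2,6-dien-1-yl acetate | IC[C@@]1(C)O[C@@H]1CC/C(C)=C/CC/C(C)=C/COC(C)=O | intermediate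
6 | (2E,6E,10R)-10-hydroxy-3,7,11-trimethyldodeca-2,6,11-trien-1-yl acetate | C=C(C)[C@H](O)CC/C(C)=C/CC/C(C)=C/COC(C)=O | intermediate
7 | (2E,6E,10R)-10-(tert-butyldimethylsilyloxy)-3,7,11-trimethyldodeca-2,6,11-trien-1-yl acetate | C=C(C)[C@H](O[Si](C)(C)C(C)(C)C)CC/C(C)=C/CC/C(C)=C/COC(C)=O | intermediate
8 | (2E,6E,10R)-10-(tert-butyldimethylsilyloxy)-3,7,11-trimethyldodeca-2,6,11-trien-1-ol | C=C(C)[C@H](O[Si](C)(C)C(C)(C)C)CC/C(C)=C/CC/C(C)=C/CO | intermediate
9 | methanesulfonate of 8 (allylic mesylate) | C=C(C)[C@H](O[Si](C)(C)C(C)(C)C)CC/C(C)=C/CC/C(C)=C/COS(C)(=O)=O | intermediate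
10 | (2E,6E,10R)-1-bromo-10-(tert-butyldimethylsilyloxy)-3,7,11-trimethyldodeca-2,6,11-triene | C=C(C)[C@H](O[Si](C)(C)C(C)(C)C)CC/C(C)=C/CC/C(C)=C/CBr | intermediate
11 | 1-(trimethylsilyl)propyne | CC#C[Si](C)(C)C | starting material
12 | 3-lithio-1-(trimethylsilyl)propyne | [Li]CC#C[Si](C)(C)C | intermediate
13 | (5E,9E,13R)-13-(tert-butyldimethylsilyloxy)-6,10,14-trimethyl-1-(trimethylsilyl)pentadeca-5,9,14-trien-1-yne | C=C(C)[C@H](O[Si](C)(C)C(C)(C)C)CC/C(C)=C/CC/C(C)=C/CCC#C[Si](C)(C)C | intermediate
14 | (5E,9E,13R)-13-(tert-butyldimethylsilyloxy)-6,10,14-trimethylpentadeca-5,9,14-trien-1-yne | C=C(C)[C@H](O[Si](C)(C)C(C)(C)C)CC/C(C)=C/CC/C(C)=C/CCC#C | intermediate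
15 | lithium acetylide of 14 | C=C(C)[C@H](O[Si](C)(C)C(C)(C)C)CC/C(C)=C/CC/C(C)=C/CCC#C[Li] | intermediate
16 | (6E,10E,14R)-14-(tert-butyldimethylsilyloxy)-7,11,15-trimethylhexadeca-6,10,15-trien-2-yn-1-ol | C=C(C)[C@H](O[Si](C)(C)C(C)(C)C)CC/C(C)=C/CC/C(C)=C/CCC#CCO | intermediate
17 | sodium cyclic alkoxyvinylalanate (1,2-oxaluminacyclopent-3-ene with Al on C7, two 2-methoxyethoxy ligands) | C=C(C)[C@H](O[Si](C)(C)C(C)(C)C)CC/C(C)=C/CC/C(C)=C/CCC1=CCO[Al-]1(OCCOC)OCCOC.[Na+] | intermediate
18 | (2Z,6E,10E,14R)-14-(tert-butyldimethylsilyloxy)-3-iodo-7,11,15-trimethylhexadeca-2,6,10,15-tetraen-1-ol | C=C(C)[C@H](O[Si](C)(C)C(C)(C)C)CC/C(C)=C/CC/C(C)=C/CC/C(I)=C/CO | intermediate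
19 | (2Z,6E,10E,14R)-1-bromo-14-(tert-butyldimethylsilyloxy)-3-iodo-7,11,15-trimethylhexadeca-2,6,10,15-tetraene | C=C(C)[C@H](O[Si](C)(C)C(C)(C)C)CC/C(C)=C/CC/C(C)=C/CC/C(I)=C/CBr | intermediate
20 | 3-furanmethanol | OCc1ccoc1 | starting material
21 | dilithiated 3-furanmethanol (lithium 2-lithiofuran-3-ylmethoxide) | [Li]OCc1ccoc1[Li] | intermediate
22 | {2-[(2Z,6E,10E,14R)-14-(tert-butyldimethylsilyloxy)-3-iodo-7,11,15-trimethylhexadeca-2,6,10,15-tetraen-1-yl]furan-3-yl}methanol | C=C(C)[C@H](O[Si](C)(C)C(C)(C)C)CC/C(C)=C/CC/C(C)=C/CC/C(I)=C/Cc1occc1CO | intermediate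
23 | {2-[(2Z,6E,10E,14R)-14-(tert-butyldimethylsilyloxy)-3-(hydroxymethyl)-7,11,15-trimethylhexadeca-2,6,10,15-tetraen-1-yl]furan-3-yl}methanol | C=C(C)[C@H](O[Si](C)(C)C(C)(C)C)CC/C(C)=C/CC/C(C)=C/CC/C(CO)=C/Cc1occc1CO | intermediate
24 | 2-[(2Z,6E,10E,14R)-14-(tert-butyldimethylsilyloxy)-3-(tert-butyldimethylsilyloxymethyl)-7,11,15-trimethylhexadeca-2,6,10,15-tetraen-1-yl]-3-(tert-butyldimethylsilyloxymethyl)furan | C=C(C)[C@H](O[Si](C)(C)C(C)(C)C)CC/C(C)=C/CC/C(C)=C/CC/C(CO[Si](C)(C)C(C)(C)C)=C/Cc1occc1CO[Si](C)(C)C(C)(C)C | intermediate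
25 | furan endoperoxide of 24 (2,3,7-trioxabicyclo[2.2.1]hept-5-ene, side chain on C1, silyloxymethyl on C6; both faces) | C=C(C)[C@H](O[Si](C)(C)C(C)(C)C)CC/C(C)=C/CC/C(C)=C/CC/C(CO[Si](C)(C)C(C)(C)C)=C/CC12OOC(O1)C=C2CO[Si](C)(C)C(C)(C)C | intermediate
26 | 5-hydroxy-4-(tert-butyldimethylsilyloxymethyl)-5-[(2Z,6E,10E,14R)-14-(tert-butyldimethylsilyloxy)-3-(tert-butyldimethylsilyloxymethyl)-7,11,15-trimethylhexadeca-2,6,10,15-tetraen-1-yl]furan-2(5H)-one (both epimers at the hemiketal carbon) | C=C(C)[C@H](O[Si](C)(C)C(C)(C)C)CC/C(C)=C/CC/C(C)=C/CC/C(CO[Si](C)(C)C(C)(C)C)=C/CC1(O)OC(=O)C=C1CO[Si](C)(C)C(C)(C)C | intermediate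
27 | methyl (2Z,6Z,10E,14E,18R)-18-(tert-butyldimethylsilyloxy)-3,7-bis(tert-butyldimethylsilyloxymethyl)-11,15,19-trimethyl-4-oxoicosa-2,6,10,14,19-pentaenoate | C=C(C)[C@H](O[Si](C)(C)C(C)(C)C)CC/C(C)=C/CC/C(C)=C/CC/C(CO[Si](C)(C)C(C)(C)C)=C/CC(=O)/C(CO[Si](C)(C)C(C)(C)C)=C\C(=O)OC | intermediate
28 | methyl (2Z,4R,6Z,10E,14E,18R)-18-(tert-butyldimethylsilyloxy)-3,7-bis(tert-butyldimethylsilyloxymethyl)-4-hydroxy-11,15,19-trimethylicosa-2,6,10,14,19-pentaenoate | C=C(C)[C@H](O[Si](C)(C)C(C)(C)C)CC/C(C)=C/CC/C(C)=C/CC/C(CO[Si](C)(C)C(C)(C)C)=C/C[C@@H](O)/C(CO[Si](C)(C)C(C)(C)C)=C\C(=O)OC | intermediate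
29 | tris-TBS ether of hippolide H, (5R)-4-(tert-butyldimethylsilyloxymethyl)-5-[(2Z,6E,10E,14R)-14-(tert-butyldimethylsilyloxy)-3-(tert-butyldimethylsilyloxymethyl)-7,11,15-trimethylhexadeca-2,6,10,15-tetraen-1-yl]furan-2(5H)-one | C=C(C)[C@H](O[Si](C)(C)C(C)(C)C)CC/C(C)=C/CC/C(C)=C/CC/C(CO[Si](C)(C)C(C)(C)C)=C/C[C@H]1OC(=O)C=C1CO[Si](C)(C)C(C)(C)C | intermediate
30 | Hippolide H, (5R)-4-(hydroxymethyl)-5-[(2Z,6E,10E,14R)-14-hydroxy-3-(hydroxymethyl)-7,11,15-trimethylhexadeca-2,6,10,15-tetraen-1-yl]furan-2(5H)-one | C=C(C)[C@H](O)CC/C(C)=C/CC/C(C)=C/CC/C(=C/C[C@H]1OC(=O)C=C1CO)CO | target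

**Step count**

Total steps: 20. Longest linear sequence: 20 steps, from farnesol (1) to 30; compounds 11 and 20 enter directly.

**Steps most likely to fail, with fallbacks**

Step 14. The deprotonation may not be site-selective (lithiation at the other furan α-position), the alkoxide may be allylated in competition, or the organolithium may attack the vinyl iodide by dehydroiodination or exchange. The fallback sets out from 19 and uses a carboxylate instead of an alkoxide as the directing group. Commercial 3-furoic acid is converted with LDA (2 equiv, THF, −78 °C) into its 2-lithio carboxylate, whose regiochemistry is enforced by the adjacent carboxylate. Alkylation with 19 should give 2-[(2Z,6E,10E,14R)-14-(tert-butyldimethylsilyloxy)-3-iodo-7,11,15-trimethylhexadeca-2,6,10,15-tetraen-1-yl]furan-3-carboxylic acid F1. Esterification (MeI, K2CO3, DMF) would give the methyl ester F2, and DIBAL-H reduction (CH2Cl2, −78 °C, which spares the vinyl iodide) comes back to the route at 22.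

Step 15. Transmetalation of the sp3 hydroxymethyl group from tin may be slow, so that butyl transfer, protodeiodination or isomerisation of the skipped diene compete. The fallback sets out from 22 and replaces cross-coupling by carbonylation and reduction. Palladium-catalysed methoxycarbonylation (Pd(OAc)2, PPh3, CO 1 atm, MeOH, Et3N, DMF, 60 °C) should convert the vinyl iodide with retention into methyl (2Z)-2-[(3E,7E,11R)-11-(tert-butyldimethylsilyloxy)-4,8,12-trimethyltrideca-3,7,12-trien-1-yl]-4-[3-(hydroxymethyl)furan-2-yl]but-2-enoate F3. DIBAL-H (CH2Cl2, −78 °C) reduces the ester to the allylic alcohol and comes back to the route at 23.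

Step 19. Facial discrimination may be poor because both ketone flanks are unsaturated chains, catecholborane may reduce the enone in a conjugate sense, or the keto ester may isomerise from Z to E so that lactonisation fails. The fallback sets out from 27 and replaces catalyst-controlled borane delivery by a stoichiometric chiral aluminium hydride. (R)-BINAL-H (THF, −100 to −78 °C) distinguishes the conjugated alkenyl flank from the saturated CH2 flank electronically, not by size, reduces enones in the 1,2-sense and leaves esters untouched at this temperature. It should give the same 4R hydroxy ester 28, which lactonises and comes back to the route at 29; no new compound is made.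

**Further compounds**

F1 | step 14 | 2-[(2Z,6E,10E,14R)-14-(tert-butyldimethylsilyloxy)-3-iodo-7,11,15-trimethylhexadeca-2,6,10,15-tetraen-1-yl]furan-3-carboxylic acid | C=C(C)[C@H](O[Si](C)(C)C(C)(C)C)CC/C(C)=C/CC/C(C)=C/CC/C(I)=C/Cc1occc1C(O)=O
F2 | step 14 | methyl 2-[(2Z,6E,10E,14R)-14-(tert-butyldimethylsilyloxy)-3-iodo-7,11,15-trimethylhexadeca-2,6,10,15-tetraen-1-yl]furan-3-carboxylate | C=C(C)[C@H](O[Si](C)(C)C(C)(C)C)CC/C(C)=C/CC/C(C)=C/CC/C(I)=C/Cc1occc1C(=O)OC
F3 | step 15 | methyl (2Z)-2-[(3E,7E,11R)-11-(tert-butyldimethylsilyloxy)-4,8,12-trimethyltrideca-3,7,12-trien-1-yl]-4-[3-(hydroxymethyl)furan-2-yl]but-2-enoate | C=C(C)[C@H](O[Si](C)(C)C(C)(C)C)CC/C(C)=C/CC/C(C)=C/CC/C(C(=O)OC)=C/Cc1occc1CO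
F0 | step 19 | none | none
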